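The numbers in the tables were generated by integration from invented constants; scatter was added.

Answer 3 questions and spend the care on the last: read the orders from the first readings, and reckon the share at 78 h from how fast X drains.

| flask | Q | E | X | time |
|---|---|---|---|---|
| north-west | 0.100 M | 0.100 M |  |  |
| south-west | 0.0600 M | 0.0600 M |  |  |
| west | 0.100 M | 0.100 M | 0.0500 M |  |
| north | 0.100 M | 0.200 M |  |  |
| north-east | 0.100 M | 0.100 M |  | 78 h |

| run | time / h | [X] / M |
|---|---|---|
| north-west run | 2.2 | 0.0137 |
| north-west run | 4.3 | 0.0218 |
| north-west run | 6.5 | 0.0311 |
| north-west run | 8.7 | 0.0368 |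
| north-west run | 11 | 0.0405 |
| north-west run | 13 | 0.0437 |
| south-west run | 2.2 | 0.0033 |
| south-west run | 4.3 | 0.0095 |
| south-west run | 6.5 | 0.0117 |
| south-west run | 8.7 | 0.0148 |
| south-west run | 11 | 0.0186 |
| south-west run | 13 | 0.0172 |
| west run | 2.2 | 0.0660 |
| west run | 4.3 | 0.0750 |
| west run | 6.5 | 0.0809 |
| west run | 8.7 | 0.0820 |
| west run | 11 | 0.0786 |
| west run | 13 | 0.0781 |
| north run | 2.2 | 0.0238 |
| north run | 4.3 | 0.0421 |
| north run | 6.5 | 0.0550 |
| north run | 8.7 | 0.0609 |
| north run | 11 | 0.0624 |
| north run | 13 | 0.0639 |

(each reading ± 8 × 10⁻⁴ M)

- apparent order in [Q] of the starting rate, round the charge of the north-west run (the rate where two percent of its Q have turned into X) (one fixed amount of X, the same in the runs compared)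
- apparent order in [E] of the starting rate, round the charge of the north-west run (the rate where two percent of its Q have turned into X)
- X in the north-east run at 78 h, as a share of the Q charged

- Overall: Q + E -> X.
- Constant volume, constant temperature.
- "The second partner" is E.
- An order is taken over about fifteen percent of the charge, up and down.

Read the order in E from the first readings, north over north-west: 0.797. Take the total order from south-west over north-west at 4.3 h, 1.63, since the scatter is a quarter of the first south-west reading. The order in Q is then 0.833. These are rough readings, taken at one time and not at one amount of X.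

Round that total up to second order and write the formation rate as kW·c(Q)·c(E). The first step of the west run reads as a gain of 7.27 mM/h, so at the mean c(Q) of that step kW is 0.859 /M/h. The west run then falls from 0.0820 M to 0.0781 M, which gives a first-order loss of 0.0113 /h. On that figure, with no further formation counted, the 0.0437 M read at 13 h in the north-west run, which has the charge of the north-east run, is down at 78 h to 20.9 % of the Q charged.

That loss is the weak link, an estimate that counts no formation in the west run, where X has gained 0.0320 M from a Q charge of 0.100 M. Reforge it at the highest west reading, at 8.7 h, taken as the top, where formation equals loss: kW·c(Q)² = kd·c(X), with c(Q) the charge less the X gained, 0.0680 M, less the X drained, kd times 8.7 h times the reading 0.0750 M at 4.3 h, taken as the mean c(X) so far. Solving gives the drain constant, the fraction of X lost per hour, 0.0268 /h, larger than the first figure.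

Now join the two ends for the north-east run. The X read at 13 h in the north-west run shrinks by 78 h to 7.67 mM. The Q then remaining, 0.0455 M, falls by second-order decay to 0.0128 M. Half of that drop has formed 14.3 h later; drain the whole drop from that moment and it leaves 8.41 mM. Commit to 16.1 %.

The forecast gives 1.2 in Q, 0.85 in E and 36 % (from 20 % to 47 %), higher than my share, on “a slow drain of X”.

The flask gives 9.57 %, with orders 0.93 in Q and 0.93 in E.

    Q + E ⇌ J, settled at all times (1.440 /M)
    J → X (0.5976 /h)
    Q + E + X → 2 X (11.84 /M²/h)
    X → Wy (0.03924 /h)

That share is less than my 16.1 %, and the fit in which E is lost by itself gives 43.3 %. For the north-east run, kd applied to the north-west reading at 13 h, with no further formation counted, gives 7.67 % of the Q charged at 78 h. Watch the late north run too: at 13 h, kd reckons a loss of 1.71 mM/h from the X read there, while the last two readings of that run show a net rise of 0.750 mM/h.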